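**Plan**

1. Locants used here: ring A is C17–C2(=C1H2)–C3–C4–C5–C18(Me2); ring B is the ether ring C5–O–C6–C17–C18; ring C is C6–C7–C8(C9H3)–C15–C16–C17; ring D is C8–C10(Br)–C11–C12–C13(C14H3)(OH)–C15.
2. Retrosynthesis: C10–Br goes back to a C10 ketone. Ring D is then cut at C12–C13: C10(=O) and C13(OH) stand 1,4 across ring D, a γ-hydroxy ketone that maps onto a homoenolate adding to a ketone, so C10–C11–C12 become a cyclopropanol beside the C15 acetyl group.
3. The cyclopropanol comes from a C8 ester (Kulinkovich). The quaternary C8 comes from Me2CuLi addition to a ring C 2-acetylcyclohexene-1-carboxylate, made from the ring C ketone by acylation, enol triflation and carbonylation.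
4. Rings B and C, the spiro centre C17 and C6 are cut together by an intramolecular Diels–Alder reaction between a ring A exo-enone (C17=C16) and a 1-alkoxy-3-silyloxy diene attached through O–C5.
5. Forward order: ring A from 2,2-dimethylcyclohexane-1,3-dione; rings B and C by the Diels–Alder reaction; the C8 and C15 substituents; ring D by strain-release cyclisation; finally the bromide.
6. Stereochemistry: C5 from CBS reduction; C17 and C6 relayed from C5 through the tether and the endo transition state; C8 by axial cuprate attack on the locked ring C; C15 by protonation (equatorial acetyl); C13 in the key step; C10 by axial hydrogen-atom transfer.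

Key step: step 13

Remark: 6 is carried as a mixture of epimers at its new carbinol carbon C2, which becomes the ketone in step 5; 17 is drawn as the open hydroxy ketone, with which any five-ring hemiketal would be in equilibrium.

**Route**

Step 1
Reactants: 1 2,2-dimethylcyclohexane-1,3-dione
Product: 2 2,2-dimethyl-3-methylidenecyclohexan-1-one
Conditions: Ph3P=CH2 (0.6 equiv), THF, 0 °C to rt
Reagents that add atoms: methylenetriphenylphosphorane, C=P(c1ccccc1)(c1ccccc1)c1ccccc1
Why: Wittig methylenation with the dione in excess should favour the mono-olefin, and the quaternary carbon between the carbonyl groups rules out enolisation towards it.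

Step 2
Reactants: 2 2,2-dimethyl-3-methylidenecyclohexan-1-one
Product: 3 (1S)-2,2-dimethyl-3-methylidenecyclohexan-1-ol
Conditions: (R)-2-methyl-CBS-oxazaborolidine (10 mol%), catecholborane, PhMe, −78 °C
Reagents that add atoms: none
Why: Corey–Bakshi–Shibata reduction, in which the quaternary carbon is the large group and the ring CH2 the small one, so the (R)-catalyst should give the (S)-carbinol (the future C5), while catecholborane at low temperature leaves the 1,1-disubstituted alkene alone.

Step 3
Reactants: 3 (1S)-2,2-dimethyl-3-methylidenecyclohexan-1-ol; 4 but-3-yn-2-one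
Product: 5 (3E)-4-{[(1S)-2,2-dimethyl-3-methylidenecyclohexyl]oxy}but-3-en-2-one
Conditions: PMe3 (10 mol%), CH2Cl2, 0 °C to rt
Reagents that add atoms: none
Why: phosphine-catalysed oxa-Michael addition of the hindered secondary alcohol to the ynone should give the (E)-β-alkoxy enone without touching the carbinol centre.

Step 4
Reactants: 5 (3E)-4-{[(1S)-2,2-dimethyl-3-methylidenecyclohexyl]oxy}but-3-en-2-one
Product: 6 (3E)-4-{[(1S)-4-hydroxy-2,2-dimethyl-3-methylidenecyclohexyl]oxy}but-3-en-2-one (both epimers at the new carbinol)
Conditions: SeO2 (0.3 equiv), tBuOOH, CH2Cl2, rt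
Reagents that add atoms: tert-butyl hydroperoxide, CC(C)(C)OO
Why: SeO2/tBuOOH allylic oxidation (ene reaction then [2,3]-shift) can only reach the ring CH2 next to the exocyclic alkene, because the other neighbour is the quaternary CMe2, and the unselective new carbinol centre is removed in step 5.

Step 5
Reactants: 6 (3E)-4-{[(1S)-4-hydroxy-2,2-dimethyl-3-methylidenecyclohexyl]oxy}but-3-en-2-one
Product: 7 (4S)-3,3-dimethyl-2-methylidene-4-{[(1E)-3-oxobut-1-en-1-yl]oxy}cyclohexan-1-one
Conditions: MnO2 (20 equiv), CH2Cl2, rt
Reagents that add atoms: none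
Why: MnO2 oxidation is selective for the allylic alcohol under neutral conditions and should give the 2-methylidene ketone, which the adjacent gem-dimethyl group shields from dimerisation.

Step 6
Reactants: 7 (4S)-3,3-dimethyl-2-methylidene-4-{[(1E)-3-oxobut-1-en-1-yl]oxy}cyclohexan-1-one
Product: 9 tricyclic keto silyl enol ether of rings A–B–C (C2 ketone; C7=C8 bearing OTBS on C8; C5 S; O on C6 trans to C18 across ring C), via silyloxydiene 8 (not isolated)
Conditions: TBSOTf (1.05 equiv), Et3N, Et2O, −78 to 0 °C; then PhMe, 90 °C
Reagents that add atoms: tert-butyldimethylsilyl trifluoromethanesulfonate, CC(C)(C)[Si](C)(C)OS(=O)(=O)C(F)(F)F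
Why: soft enolisation of the more Lewis-basic vinylogous ester should give a 1-alkoxy-3-silyloxy (Danishefsky-type) diene that adds to the exo-enone in an intramolecular Diels–Alder reaction over the three-atom tether O–C5–C18, the tether relaying C5 to C17 and the endo position of the C2 carbonyl under the (E)-dienyl ether placing the oxygen on C6 trans to C18.

Step 7
Reactants: 9 tricyclic keto silyl enol ether
Product: 11 tricyclic ketone (C2 methylidene; C8 ketone), via methylidene silyl enol ether 10 (not isolated)
Conditions: Cp2TiMe2 (3 equiv), PhMe, 75 °C; then TBAF, AcOH, THF, 0 °C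
Reagents that add atoms: dimethyltitanocene (Cp2TiMe2), C[Ti](C)(C1C=CC=C1)C1C=CC=C1
Why: Petasis methylenation copes with the hindered, enolisable C2 ketone while the ring C ketone stays masked as its silyl enol ether, and buffered fluoride then frees the C8 ketone without base-induced β-elimination of the C6 ether.

Step 8
Reactants: 11 tricyclic ketone (C2 methylidene; C8 ketone)
Product: 12 C15-acetyl derivative of 11, drawn as the C8 enol of the β-diketone
Conditions: LiN(iPr)2 (2.1 equiv), THF, −78 °C; 1-acetylbenzotriazole (1.0 equiv), −78 to −40 °C; aq. NH4Cl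
Reagents that add atoms: 1-acetylbenzotriazole, CC(=O)n1nnc2ccccc12
Why: kinetic deprotonation should occur at C15, away from the more hindered C7 next to the alkoxy-bearing C6, and the lithium enolate is C-acylated by the acylbenzotriazole (Claisen-type acylation), the second equivalent of base taking up the acidic proton of the β-diketone as it forms.

Step 9
Reactants: 12 enolised β-diketone
Product: 13 C8 enol triflate (C8=C15; acetyl on C15)
Conditions: Tf2O, iPr2NEt, CH2Cl2, −78 °C
Reagents that add atoms: trifluoromethanesulfonic anhydride, O=S(=O)(OS(=O)(=O)C(F)(F)F)C(F)(F)F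
Why: enol triflation should take the ring oxygen, since 2-acetylcyclohexanones enolise mainly towards the endocyclic double bond, giving the vinylogous acyl triflate at C8.

Step 10
Reactants: 13 C8 enol triflate
Product: 14 methyl ester at C8 (C8=C15; acetyl on C15)
Conditions: CO (1 atm), MeOH, Pd(OAc)2 (5 mol%), PPh3 (10 mol%), Et3N, DMF, 50 °C
Reagents that add atoms: carbon monoxide, [C-]#[O+]; methanol, CO
Why: palladium-catalysed methoxycarbonylation of the enol triflate, for which β-triflyloxy enones are good substrates, installs C10 at the ester oxidation level.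

Step 11
Reactants: 14 methyl ester at C8
Product: 15 C8 quaternary ester (C9 methyl axial; CO2Me equatorial) with the C15=C13 trimethylsilyl enol ether (either alkene geometry)
Conditions: Me2CuLi (1.5 equiv), TMSCl, Et2O, −78 to −30 °C
Reagents that add atoms: lithium dimethylcuprate, [Li+].C[Cu-]C; chlorotrimethylsilane, C[Si](C)(C)Cl
Why: cuprate conjugate addition should occur β to the ketone (α to the ester) of the doubly activated alkene by axial attack on ring C, which the trans-fused ring B locks, from the face carrying only the axial hydrogens on C6 and C16, so the methyl ends up axial and the ester equatorial, and the enolate is kept as its silyl enol ether.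

Step 12
Reactants: 15 C8 quaternary ester
Product: 17 keto cyclopropanol (1-hydroxycyclopropyl on C8; equatorial acetyl on C15), via cyclopropanol silyl enol ether 16 (not isolated)
Conditions: EtMgBr (4 equiv), Ti(OiPr)4 (0.3 equiv), THF, 0 °C to rt; then aq. citric acid, THF, 0 °C
Reagents that add atoms: ethylmagnesium bromide, CC[Mg]Br
Why: Kulinkovich cyclopropanation converts the ester into the cyclopropanol that holds C10, C11 and C12 while the ketone is masked, and hydrolysis of the enol ether protonates C15 from the axial face away from the C9 methyl, leaving the acetyl group equatorial, which is also the thermodynamic epimer.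

Step 13
Reactants: 17 keto cyclopropanol
Product: 20 tetracyclic hydroxy ketone (C10 ketone; C13 tertiary alcohol with axial OH cis to the C9 methyl), via zinc homoenolate 18 (not isolated), via trimethylsilyl ether 19 (not isolated)
Conditions: Et2Zn (2.2 equiv), THF, 0 °C to rt; TMSCl (2.5 equiv), 40 °C; then 1 M HCl, THF, 0 °C
Reagents that add atoms: none
Why: Proposed new method: Et2Zn deprotonates the cyclopropanol and the zinc cyclopropoxide opens by β-carbon elimination, driven by about 27 kcal/mol of ring strain (C11 and C12 are equivalent, so a single homoenolate forms), to the β-zincio ketone 18, whose C12–Zn bond adds to the C13 carbonyl of the neighbouring acetyl group once TMSCl activates it and then caps the alkoxide, which makes ring closure irreversible while reclosure to the cyclopropoxide stays reversible. The closest known reaction types are the Et2Zn-mediated opening of cyclopropanols to zinc homoenolates and the TMSCl-promoted 1,2-addition of zinc homoenolates to aldehydes; intramolecular capture by a ketone has not been shown. Ring D closes in the 6-exo-trig mode (C12 onto C13=O; ring atoms C8, C10, C11, C12, C13 and C15) and is trans-fused to ring C because both tethers are equatorial. C13 is set in a chair transition state in which the C14 methyl is equatorial, since an axial methyl would meet the axial C9 methyl in a 1,3-diaxial clash, so the oxygen ends up axial and cis to C9, while C8 and C15 enter the step already set by steps 11 and 12. The step needs carbonyl addition to outrun enolisation of the methyl ketone, β-hydride loss and simple protonation: alkylzinc reagents are too weakly basic to enolise ketones and slow to β-eliminate, and the 1,4-spacing of C10 and C13 across ring D makes the six-membered closure the only strain-free outlet for the homoenolate.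

Step 14
Reactants: 20 tetracyclic hydroxy ketone
Product: 22 C10 gem-dibromide, via silyl hydrazone 21 (not isolated)
Conditions: TBSNHNHTBS, Sc(OTf)3 (1 mol%), CHCl3, 55 °C; then CuBr2, Et3N, MeOH, 0 °C to rt
Reagents that add atoms: copper dibromide, [Cu+2].[Br-].[Br-]
Why: hydrazone-to-gem-dihalide conversion, in which divalent copper oxidises the silyl hydrazone of the hindered C10 ketone to the diazo compound that takes up two bromines with loss of N2, should leave the exocyclic alkene and the tertiary alcohol untouched.

Step 15
Reactants: 22 C10 gem-dibromide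
Product: 23 target (5S,6R,8S,10S,13R,15S,17R in the locants used here)
Conditions: Bu3SnH (1.05 equiv), Et3B (0.2 equiv), air, PhMe, −20 °C
Reagents that add atoms: none
Why: radical monoreduction with tin hydride stops at the monobromide because the first C–Br bond of a gem-dibromide is cleaved much faster, and the α-bromo radical at C10 should take hydrogen along the axial path anti to the axial C9 methyl, leaving bromine equatorial as in the target.

**Compound list**

1 | 2,2-dimethylcyclohexane-1,3-dione | CC1(C)C(=O)CCCC1=O | starting material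
2 | 2,2-dimethyl-3-methylidenecyclohexan-1-one | C=C1CCCC(=O)C1(C)C | intermediate
3 | (1S)-2,2-dimethyl-3-methylidenecyclohexan-1-ol | C=C1CCC[C@H](O)C1(C)C | intermediate
4 | but-3-yn-2-one | CC(=O)C#C | starting material
5 | (3E)-4-{[(1S)-2,2-dimethyl-3-methylidenecyclohexyl]oxy}but-3-en-2-one | C=C1CCC[C@H](O/C=C/C(C)=O)C1(C)C | intermediate
6 | (3E)-4-{[(1S)-4-hydroxy-2,2-dimethyl-3-methylidenecyclohexyl]oxy}but-3-en-2-one, epimers at C4 of the ring | C=C1C(O)CC[C@H](O/C=C/C(C)=O)C1(C)C | intermediate
7 | (4S)-3,3-dimethyl-2-methylidene-4-{[(1E)-3-oxobut-1-en-1-yl]oxy}cyclohexan-1-one | C=C1C(=O)CC[C@H](O/C=C/C(C)=O)C1(C)C | intermediate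
8 | (4S)-4-{[(1E)-3-(tert-butyldimethylsilyloxy)buta-1,3-dien-1-yl]oxy}-3,3-dimethyl-2-methylidenecyclohexan-1-one | C=C1C(=O)CC[C@H](O/C=C/C(=C)O[Si](C)(C)C(C)(C)C)C1(C)C | intermediate
9 | tricycle A–B–C: C2 ketone, C7=C8 silyl enol ether (OTBS on C8), O on C6 trans to C18 | O=C1CC[C@@H]2O[C@@H]3C=C(O[Si](C)(C)C(C)(C)C)CC[C@]13C2(C)C | intermediate
10 | C2-methylidene analogue of 9 | C=C1CC[C@@H]2O[C@@H]3C=C(O[Si](C)(C)C(C)(C)C)CC[C@]13C2(C)C | intermediate
11 | tricycle A–B–C: C2 methylidene, C8 ketone | C=C1CC[C@@H]2O[C@@H]3CC(=O)CC[C@]13C2(C)C | intermediate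
12 | C15-acetyl derivative of 11 as the C8 enol (C8=C15) | C=C1CC[C@@H]2O[C@@H]3CC(O)=C(C(C)=O)C[C@]13C2(C)C | intermediate
13 | C8 enol triflate of 12 | C=C1CC[C@@H]2O[C@@H]3CC(OS(=O)(=O)C(F)(F)F)=C(C(C)=O)C[C@]13C2(C)C | intermediate
14 | C8 methyl ester, C8=C15, C15 acetyl | C=C1CC[C@@H]2O[C@@H]3CC(C(=O)OC)=C(C(C)=O)C[C@]13C2(C)C | intermediate
15 | C8 quaternary (axial C9 methyl, equatorial CO2Me), C15=C13(OTMS)CH3 enol ether of either geometry | C=C1CC[C@@H]2O[C@@H]3C[C@](C)(C(=O)OC)C(=C(C)O[Si](C)(C)C)C[C@]13C2(C)C | intermediate
16 | 1-hydroxycyclopropyl on C8 in place of the ester of 15 | C=C1CC[C@@H]2O[C@@H]3C[C@](C)(C4(O)CC4)C(=C(C)O[Si](C)(C)C)C[C@]13C2(C)C | intermediate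
17 | keto cyclopropanol: 1-hydroxycyclopropyl (equatorial) and methyl (axial) on C8, equatorial acetyl on C15 | C=C1CC[C@@H]2O[C@@H]3C[C@](C)(C4(O)CC4)[C@@H](C(C)=O)C[C@]13C2(C)C | intermediate
18 | ethylzinc homoenolate (C12–Zn, C10 ketone) | C=C1CC[C@@H]2O[C@@H]3C[C@](C)(C(=O)CC[Zn]CC)[C@@H](C(C)=O)C[C@]13C2(C)C | intermediate
19 | trimethylsilyl ether of 20 | C=C1CC[C@@H]2O[C@@H]3C[C@]4(C)C(=O)CC[C@@](C)(O[Si](C)(C)C)[C@H]4C[C@]13C2(C)C | intermediate
20 | tetracycle: C10 ketone, C13 tertiary alcohol (OH axial, cis to C9 methyl) | C=C1CC[C@@H]2O[C@@H]3C[C@]4(C)C(=O)CC[C@@](C)(O)[C@H]4C[C@]13C2(C)C | intermediate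
21 | N-tert-butyldimethylsilyl hydrazone of 20 at C10 | C=C1CC[C@@H]2O[C@@H]3C[C@]4(C)C(=NN[Si](C)(C)C(C)(C)C)CC[C@@](C)(O)[C@H]4C[C@]13C2(C)C | intermediate
22 | C10 gem-dibromide | C=C1CC[C@@H]2O[C@@H]3C[C@]4(C)C(Br)(Br)CC[C@@](C)(O)[C@H]4C[C@]13C2(C)C | intermediate
23 | target, equatorial bromide at C10 | C=C1CC[C@@H]2O[C@@H]3C[C@]4(C)[C@@H](Br)CC[C@@](C)(O)[C@H]4C[C@]13C2(C)C | target

**Count and risks**

Total step count: 15. Longest linear sequence: 15 steps (from 1; 4 is bought).

Steps most likely to fail:

1. Step 13 (proposed new method). The cyclopropanol may open without ring closure: the zinc homoenolate is protonated on work-up or recloses, so the substrate is recovered. The fallback sets out from 17. Oxidative ring opening with Pd(OAc)2 (10 mol%), pyridine and O2 in PhMe at 80 °C should give the vinyl ketone F1. SmI2 in THF with tBuOH at −78 °C then closes ring D by ketyl–olefin reductive cyclisation, the C13 ketyl attacking the polarity-matched enone terminus C12 in the 6-endo mode. This comes back to the route at 20.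

2. Step 6. Silylation may be unselective (dienolisation of the ring A enone), or a stepwise Lewis-acid pathway may erode facial selectivity at C6. The fallback sets out from 6. Ac2O, pyridine and DMAP give the allylic acetate F2; TBSOTf and Et3N then form the diene as the silyloxydiene acetate F3 while no enone is present; iBu2AlH in CH2Cl2 at −78 °C removes the acetate to give the dienyl allylic alcohol F4. MnO2 then forms 8 free of silyl triflate, and warming in PhMe closes the rings thermally. This comes back at 9.

3. Step 14. The α-bromo intermediate may lose a proton to give the vinyl bromide, or be intercepted by the C13 hydroxyl across ring D, instead of taking up the second bromide. The fallback sets out from 20. mCPBA masks the exocyclic alkene as the spiro-epoxide ketone F5; TBSNHNHTBS with Sc(OTf)3 gives the epoxy silyl hydrazone F6; Br2 with 2-tert-butyl-1,1,3,3-tetramethylguanidine gives the epoxy vinyl bromide F7. Hydrogen-atom-transfer hydrogenation with Mn(dpm)3, PhSiH3 and tBuOOH in iPrOH should deliver hydrogen axially at C10 to give the epoxy bromide F8. Cp2TiCl (trivalent titanium, from Cp2TiCl2 and Zn) then deoxygenates the epoxide back to the alkene. This comes back at 23.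

**Further compounds**

F1 | step 13 | vinyl ketone (acryloyl on C8, acetyl on C15) | C=C1CC[C@@H]2O[C@@H]3C[C@](C)(C(=O)C=C)[C@@H](C(C)=O)C[C@]13C2(C)C
F2 | step 6 | allylic acetate of 6 | C=C1C(OC(C)=O)CC[C@H](O/C=C/C(C)=O)C1(C)C
F3 | step 6 | silyloxydiene acetate | C=C1C(OC(C)=O)CC[C@H](O/C=C/C(=C)O[Si](C)(C)C(C)(C)C)C1(C)C
F4 | step 6 | dienyl allylic alcohol | C=C1C(O)CC[C@H](O/C=C/C(=C)O[Si](C)(C)C(C)(C)C)C1(C)C
F5 | step 14 | spiro-epoxide ketone (C1–C2 epoxide of 20) | O1CC12CC[C@@H]3O[C@@H]4C[C@]5(C)C(=O)CC[C@@](C)(O)[C@H]5C[C@]24C3(C)C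
F6 | step 14 | epoxy silyl hydrazone | O1CC12CC[C@@H]3O[C@@H]4C[C@]5(C)C(=NN[Si](C)(C)C(C)(C)C)CC[C@@](C)(O)[C@H]5C[C@]24C3(C)C
F7 | step 14 | epoxy vinyl bromide (C10=C11) | O1CC12CC[C@@H]3O[C@@H]4C[C@]5(C)C(Br)=CC[C@@](C)(O)[C@H]5C[C@]24C3(C)C
F8 | step 14 | epoxy bromide (equatorial Br at C10) | O1CC12CC[C@@H]3O[C@@H]4C[C@]5(C)[C@@H](Br)CC[C@@](C)(O)[C@H]5C[C@]24C3(C)C
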